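At early times neither run shows a lag: E falls and L rises from the first reading.

common to all: E 46 mM
- Saturday's: D 46 mM; run made earlier
- Friday's: D 69 mM; run made earlier
- flask: D 92.0 mM; time 25 min; volume of the second phase over the first 2.0

- Saturday's (time / min: L / %, E / %): 1.50: 2.3, 98.1; 3.00: 3.0, 96.7; 6.00: 7.5, 93.0; 10.0: 10.9, 88.0; 20.0: 17.1, 79.6
- Friday's (time / min: L / %, E / %): 1.50: 2.1, 96.7; 3.00: 6.6, 94.1; 6.00: 10.4, 89.3; 10.0: 13.9, 82.7; 20.0: 21.2, 70.1

(each reading ± 0.5 percentage points)

- in the second phase: D; everything else is in the first
- charges count per volume of the first phase; a concentration in a rate is the amount of a species over the volume of its own phase; every rate counts per litre of the first phase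
- steps thought possible: G <-> D; G + L -> J; E + G -> L; G <-> X
- the earlier runs hold the two phases in the same ratio of volumes as the flask asked about

- the L standing at 25 min, as a percentage of the E charged
- part of the E charged that has reacted at 25 min

The number to carry is κ, the pseudo-first-order loss of E per minute per equivalent of D charged, that is, minus the logarithm of the fraction of E left, over equivalents and time. Saturday's last reading gives 0.0114 min⁻¹ and Friday's 0.0118 min⁻¹, so the mean 0.0116 min⁻¹ serves both.

The new flask holds 2.00 equivalents of D, so its E is reckoned to fall with a first-order constant of 0.0232 min⁻¹. L is used up as well, and a selectivity factor for L against E taken at 2 gives L = x(1 − x), with x the fraction of E left. For the last readings that formula gives 16.2% on Saturday's run against 17.1% read, and 21.0% on Friday's against 21.2%.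

On this curve L tops at a quarter of the charge, at x of one half, and J crosses L there, at 29.8 min. At 25 min the reckoning here has x at 55.9%, so 44.1% has reacted and L stands at 24.6%. The slope of L there is down to 0.0660 of its start, so L sits on the flat shoulder.

The forecast puts L at 25.2% (22.5% to 28%) with 43% of E reacted (39.5% to 47.5%), on the ground that “the rate scales about linearly with D”. Its L is 0.60 percentage points above the reckoning here.

The flask gives 25.4% of L with 43.4% reacted, and L still stands at 24.8% at 50.0 min.

    G ⇌ D, rate k1*([G] - [D]/K1) per volume of the first phase (partition coefficient = 0.620, kL = 4.90 min⁻¹)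
    G + L → J (k = 1.80 L mol⁻¹ min⁻¹)
    E + G → L (k = 0.960 L mol⁻¹ min⁻¹)
    G ⇌ X (K = 1.00, k = 2.10 min⁻¹)

Backed out of this flask, κ is 0.0114 min⁻¹, a little lower than the 0.0116 min⁻¹ read from the runs. Carried to the same flask read at 1.0 h, the value from the runs puts E at 24.9%. That flask holds 33.3%, a κ of 0.00916 min⁻¹, with D at 17.3% of its own charge.

The runs are calculated for substances that don't exist, and the scatter is random.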